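**Plan**
- Retrosynthesis: the acid side chain is cut at its central sp2–sp2 bond (Suzuki–Miyaura) and the dienoate at the C=C next to the ring (Horner–Wadsworth–Emmons). The ring alkene C6=C7 is then moved back to C7=C7a with an oxygen (from boron) on C6. Last, the cyclohexene is cut at C5–C6 and C4–C3a.
- Enabling feature: in the cyclohexene ring, C4 and C5 carry trans sp2 substituents (the imprint of an E-dienophile). C3a–C7a–C7–C6, with the cyclopentane fused at C3a/C7a, is a 1-vinylcyclopentene diene once C6=C7 is shifted by one position; a boron on C6 marks where the double bond must return.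
- Forward: dienylboronate + auxiliary-bound enynoate → Diels–Alder (cyclohexene onto the preformed cyclopentene) → C–B to C–OH and lactone → lactol → dienoate → inverted formate → Pd–H 1,3-transposition (trans ring fusion) → alkyne → alkenylboronate → Suzuki coupling.
- Stereochemistry: the (R)-4-benzyloxazolidinone fixes C4/C5 absolutely and the endo transition state fixes C3a and C6. C6 then relays to C7a (H delivered anti to the inverted formate). E-alkenes come from the olefination, syn-hydroboration and syn-hydrozirconation.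

Key step: step 4

Remark: hexahydro-1H-indene numbering of the target is used for all bicyclic compounds (C3a/C7a ring fusion, C4 dienoate carbon, C5 acid-chain carbon, C6=C7 ring alkene). β is the ring face carrying H-3a and H-4 in the target; α is the opposite face (H-5, H-7a). Compounds 1, 2, 4, 5, 7, 14 and 20 are taken as commercial.

**Step 1**
Reactants: 1 1-ethynylcyclopent-1-ene; 2 pinacolborane
Product: 3 2-[(E)-2-(cyclopent-1-en-1-yl)ethenyl]-4,4,5,5-tetramethyl-1,3,2-dioxaborolane
Conditions: HBpin (1.1 equiv), Cp2Zr(H)Cl (5 mol%), Et3N (10 mol%), neat, 60 °C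
Reagents that add atoms: none
Why: Zirconium-catalysed syn-hydroboration of the terminal alkyne should give the (E)-alkenylboronate only, the trisubstituted ring alkene being inert.

**Step 2**
Reactants: 4 3-(trimethylsilyl)prop-2-ynal; 5 (diethoxyphosphoryl)acetic acid
Product: 6 (E)-5-(trimethylsilyl)pent-2-en-4-ynoic acid
Conditions: 5, n-BuLi (2.1 equiv), THF, −78 °C; then 4, −78 → 0 °C; aq. HCl
Reagents that add atoms: none
Why: Horner–Wadsworth–Emmons olefination with the phosphonoacetate dianion should give the (E)-enynoic acid directly, the C-silyl group surviving the acidic work-up.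

**Step 3**
Reactants: 6 (E)-5-(trimethylsilyl)pent-2-en-4-ynoic acid; 7 (R)-4-benzyl-1,3-oxazolidin-2-one
Product: 9 (R)-4-benzyl-3-[(E)-5-(trimethylsilyl)pent-2-en-4-ynoyl]-1,3-oxazolidin-2-one, via mixed pivalic anhydride 8 (not isolated)
Conditions: PivCl, Et3N, THF, −20 °C; then 7, LiCl, −20 °C → rt
Reagents that add atoms: none
Why: N-acylation of the oxazolidinone through the mixed anhydride (LiCl-assisted) is a standard way to N-enoyl imides and should leave the E-alkene and silyl alkyne untouched.

**Step 4**
Reactants: 3 dienylboronate; 9 N-enynoyl oxazolidinone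
Product: 10 (R)-4-benzyl-3-{[6α-(4,4,5,5-tetramethyl-1,3,2-dioxaborolan-2-yl)-5β-[(trimethylsilyl)ethynyl]-2,3,3a,4,5,6-hexahydro-1H-inden-4α-yl]carbonyl}-1,3-oxazolidin-2-one (H-3a, H-4 and H-6 β; H-5 α; alkene C7=C7a)
Conditions: Me2AlCl (1.5 equiv), CH2Cl2, −78 → −20 °C
Reagents that add atoms: none
Why: A concerted, asynchronous [4π+2π] cycloaddition joins the s-cis dienylboronate (C6=C7–C7a=C3a) to the Al-chelated, s-cis N-enoyl imide, the vinyl terminus C6 bonding to the electrophilic β-carbon (C5) and the ring carbon C3a to the α-carbon (C4); the closest precedents are Lewis-acid-promoted Diels–Alder reactions of N-enoyl oxazolidinone auxiliaries with acyclic dienes and Diels–Alder reactions of 1-boryl dienes that give cyclic allylboronates. The cyclohexene ring is closed by intermolecular [4+2] annulation onto the cyclopentene C3a=C7a bond, leaving a C7=C7a alkene. C4 and C5 should come out trans because the E-dienophile reacts suprafacially, and their absolute configuration is fixed by the (R)-benzyl group, which blocks one face of the chelated imide so that the diene adds to the Cα-Re face. C3a and C6 are set relative to C4 by the endo transition state (imide carbonyl under the diene) together with the E-geometry of the vinylboronate, placing H-3a cis to H-4 and boron cis to the C4 acyl group. The step needs regio- and endo-selectivity: the first should follow from the alkyl pattern of the semicyclic diene (charge developing over C7–C7a–C3a as C6 attacks) and the weak directing power of boron, the second from the chelated imide.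

**Step 5**
Reactants: 10 Diels–Alder adduct
Product: 12 bridged γ-lactone (C4 carbonyl–O–C6α) carrying the 5β-[(trimethylsilyl)ethynyl] group and the C7=C7a alkene, via hydroxy imide 11 (not isolated)
Conditions: NaBO3·4H2O, THF/pH 7 buffer, 0 °C → rt; then Et3N, DMAP (cat.), CH2Cl2, rt
Reagents that add atoms: sodium perborate, [Na+].[Na+].O[B-]1(O)OO[B-](O)(O)OO1
Why: Perborate oxidation of the allylic boronate proceeds with retention (1,2-shift from boron to oxygen) to the 6α-alcohol, which is cis-1,3 to the C4 acyl group and should transacylate intramolecularly, closing the lactone and releasing the auxiliary.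

**Step 6**
Reactants: 12 bridged lactone
Product: 13 bridged lactol (anomeric mixture)
Conditions: DIBAL-H (1.1 equiv), CH2Cl2, −78 °C; aq. K/Na tartrate
Reagents that add atoms: none
Why: Half-reduction of a lactone at −78 °C stops at the tetrahedral aluminium acetal, so the lactol (a masked C4 aldehyde with C6-OH) is expected.

**Step 7**
Reactants: 13 lactol; 14 methyl (E)-4-(dimethoxyphosphoryl)but-2-enoate
Product: 15 methyl (2E,4E)-5-{6α-hydroxy-5β-[(trimethylsilyl)ethynyl]-2,3,3a,4,5,6-hexahydro-1H-inden-4α-yl}penta-2,4-dienoate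
Conditions: 14 (2.5 equiv), LiHMDS (2.4 equiv), THF, −78 → 0 °C; quench cold with AcOH
Reagents that add atoms: none
Why: The lactol opens to the hydroxy aldehyde, and vinylogous Horner–Wadsworth–Emmons olefination should give the (E,E)-dienoate; low temperature and the preformed lithium phosphonate limit epimerisation at C4, and oxa-conjugate addition would have to form a strained bridged ether.

**Step 8**
Reactants: 15 6α-allylic alcohol
Product: 16 methyl (2E,4E)-5-{6β-(formyloxy)-5β-[(trimethylsilyl)ethynyl]-2,3,3a,4,5,6-hexahydro-1H-inden-4α-yl}penta-2,4-dienoate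
Conditions: HCO2H, PPh3, DIAD, THF, 0 °C → rt
Reagents that add atoms: formic acid, O=CO
Why: Mitsunobu esterification displaces the pseudoaxial C6 oxyphosphonium with inversion; H-5 is syn to the leaving group, so anti-elimination toward C5 is not available, and SN2′ attack would have to occur at the fully substituted C7a.

**Step 9**
Reactants: 16 6β-allylic formate
Product: 17 methyl (2E,4E)-5-{5β-[(trimethylsilyl)ethynyl]-2,3,3a,4,5,7a-hexahydro-1H-inden-4α-yl}penta-2,4-dienoate (trans-fused: H-3a β, H-7a α; alkene C6=C7)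
Conditions: Pd(acac)2 (5 mol%), n-Bu3P (5 mol%), THF, rt
Reagents that add atoms: none
Why: In this Tsuji–Trost-type formate hydrogenolysis, Pd(0) ionises the formate with inversion (Pd on the α-face), decarboxylation gives a π-allyl palladium hydride, and the hydride is transferred on the Pd face to the more substituted terminus C7a, which should create the trans ring fusion and move the alkene to C6=C7.

**Step 10**
Reactants: 17 silyl alkyne
Product: 18 methyl (2E,4E)-5-(5β-ethynyl-2,3,3a,4,5,7a-hexahydro-1H-inden-4α-yl)penta-2,4-dienoate (trans-fused)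
Conditions: K2CO3 (0.3 equiv), MeOH, 0 °C → rt
Reagents that add atoms: none
Why: Methanolysis of the C(sp)–Si bond is fast under catalytic carbonate and degenerate for the methyl ester, so only the terminal alkyne should be unveiled.

**Step 11**
Reactants: 18 terminal alkyne; 2 pinacolborane
Product: 19 methyl (2E,4E)-5-{5β-[(E)-2-(4,4,5,5-tetramethyl-1,3,2-dioxaborolan-2-yl)ethenyl]-2,3,3a,4,5,7a-hexahydro-1H-inden-4α-yl}penta-2,4-dienoate
Conditions: HBpin (1.5 equiv), Cp2Zr(H)Cl (10 mol%), Et3N (10 mol%), CH2Cl2, rt
Reagents that add atoms: none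
Why: Catalytic syn-hydroboration is selective for the terminal alkyne over the disubstituted alkenes and the ester and should give the (E)-alkenylboronate.

**Step 12**
Reactants: 20 methyl hex-5-ynoate
Product: 22 methyl (E)-6-iodohex-5-enoate, via alkenylzirconocene 21 (not isolated)
Conditions: Cp2Zr(H)Cl (1.2 equiv), THF, rt; then I2, 0 °C
Reagents that add atoms: iodine, II
Why: Syn-hydrozirconation of the terminal alkyne followed by iodinolysis with retention should give the (E)-alkenyl iodide, the remote ester reacting much more slowly than the alkyne.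

**Step 13**
Reactants: 22 methyl (E)-6-iodohex-5-enoate
Product: 23 (E)-6-iodohex-5-enoic acid
Conditions: LiOH·H2O, THF/H2O, 0 °C → rt; then aq. HCl to pH 3
Reagents that add atoms: lithium hydroxide, [Li+].[OH-]
Why: Simple saponification of an unhindered methyl ester leaves the alkenyl iodide untouched.

**Step 14**
Reactants: 19 alkenylboronate; 23 (E)-6-iodohex-5-enoic acid
Product: 24 aplidic acid A, (5E,7E)-8-[(3aR,4R,5R,7aS)-4-[(1E,3E)-5-methoxy-5-oxopenta-1,3-dien-1-yl]-2,3,3a,4,5,7a-hexahydro-1H-inden-5-yl]octa-5,7-dienoic acid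
Conditions: Pd(dppf)Cl2 (5 mol%), K3PO4 (4 equiv), THF/H2O, rt; acidify to pH 4
Reagents that add atoms: none
Why: Suzuki–Miyaura coupling of two (E)-alkenyl partners is stereoretentive, tolerates the carboxylate and, at room temperature with phosphate, should not hydrolyse the conjugated methyl ester, so the free acid is obtained without a protecting group.

**Compound list**
1 | 1-ethynylcyclopent-1-ene | C#CC1=CCCC1 | starting material
2 | pinacolborane | CC1(C)OBOC1(C)C | starting material
3 | 2-[(E)-2-(cyclopent-1-en-1-yl)ethenyl]-4,4,5,5-tetramethyl-1,3,2-dioxaborolane | CC1(C)OB(/C=C/C2=CCCC2)OC1(C)C | intermediate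
4 | 3-(trimethylsilyl)prop-2-ynal | C[Si](C)(C)C#CC=O | starting material
5 | (diethoxyphosphoryl)acetic acid | CCOP(=O)(CC(=O)O)OCC | starting material
6 | (E)-5-(trimethylsilyl)pent-2-en-4-ynoic acid | C[Si](C)(C)C#C/C=C/C(=O)O | intermediate
7 | (R)-4-benzyl-1,3-oxazolidin-2-one | O=C1N[C@H](Cc2ccccc2)CO1 | starting material
8 | (E)-5-(trimethylsilyl)pent-2-en-4-ynoic pivalic anhydride | C[Si](C)(C)C#C/C=C/C(=O)OC(=O)C(C)(C)C | intermediate (not isolated)
9 | (R)-4-benzyl-3-[(E)-5-(trimethylsilyl)pent-2-en-4-ynoyl]-1,3-oxazolidin-2-one | C[Si](C)(C)C#C/C=C/C(=O)N1[C@H](Cc2ccccc2)COC1=O | intermediate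
10 | Diels–Alder adduct: 4α-acyl (imide), 5β-silylethynyl, 6α-Bpin, H-3a β, C7=C7a | O=C([C@@H]1[C@@H]2CCCC2=C[C@H](B3OC(C)(C)C(C)(C)O3)[C@H]1C#C[Si](C)(C)C)N1[C@H](Cc2ccccc2)COC1=O | intermediate
11 | 6α-hydroxy imide | O=C([C@@H]1[C@@H]2CCCC2=C[C@H](O)[C@H]1C#C[Si](C)(C)C)N1[C@H](Cc2ccccc2)COC1=O | intermediate (not isolated)
12 | bridged γ-lactone (C4 carbonyl–O–C6α), 5β-silylethynyl, C7=C7a | O=C1O[C@H]2C=C3CCC[C@H]3[C@@H]1[C@@H]2C#C[Si](C)(C)C | intermediate
13 | bridged lactol (anomeric mixture) | OC1O[C@H]2C=C3CCC[C@H]3[C@@H]1[C@@H]2C#C[Si](C)(C)C | intermediate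
14 | methyl (E)-4-(dimethoxyphosphoryl)but-2-enoate | COC(=O)/C=C/CP(=O)(OC)OC | starting material
15 | methyl (2E,4E)-5-{6α-hydroxy-5β-[(trimethylsilyl)ethynyl]-2,3,3a,4,5,6-hexahydro-1H-inden-4α-yl}penta-2,4-dienoate | COC(=O)/C=C/C=C/[C@@H]1[C@@H]2CCCC2=C[C@H](O)[C@H]1C#C[Si](C)(C)C | intermediate
16 | 6β-formate of 15 (C6 inverted) | COC(=O)/C=C/C=C/[C@@H]1[C@@H]2CCCC2=C[C@@H](OC=O)[C@H]1C#C[Si](C)(C)C | intermediate
17 | trans-fused silyl alkyne, alkene C6=C7 | COC(=O)/C=C/C=C/[C@@H]1[C@@H]2CCC[C@H]2C=C[C@H]1C#C[Si](C)(C)C | intermediate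
18 | trans-fused terminal alkyne | COC(=O)/C=C/C=C/[C@@H]1[C@@H]2CCC[C@H]2C=C[C@H]1C#C | intermediate
19 | trans-fused (E)-alkenyl pinacol boronate | COC(=O)/C=C/C=C/[C@@H]1[C@@H]2CCC[C@H]2C=C[C@H]1/C=C/B1OC(C)(C)C(C)(C)O1 | intermediate
20 | methyl hex-5-ynoate | C#CCCCC(=O)OC | starting material
21 | methyl (E)-6-[chlorobis(cyclopentadienyl)zirconio]hex-5-enoate | COC(=O)CCC/C=C/[Zr](Cl)(C1C=CC=C1)C1C=CC=C1 | intermediate (not isolated)
22 | methyl (E)-6-iodohex-5-enoate | COC(=O)CCC/C=C/I | intermediate
23 | (E)-6-iodohex-5-enoic acid | OC(=O)CCC/C=C/I | intermediate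
24 | aplidic acid A | COC(=O)/C=C/C=C/[C@@H]1[C@@H]2CCC[C@H]2C=C[C@H]1/C=C/C=C/CCCC(=O)O | target

**Step count:** 14 steps in total. Longest linear sequence: 11 steps (2, 3, 4, 5, 6, 7, 8, 9, 10, 11, 14).

**Steps most likely to fail**

Step 4. The electron-neutral, hindered dienylboronate may react sluggishly with the β-substituted imide, with Lewis-acid-induced protodeboronation or oligomerisation of the diene, or erosion of regiocontrol. The fallback changes the activation mode to iminium catalysis and drops auxiliary, lactone and lactol; it sets out from 4 and 3 and returns at 15. Wittig olefination of 4 with (triphenylphosphoranylidene)acetaldehyde (toluene, rt) should give (E)-5-(trimethylsilyl)pent-2-en-4-ynal F1. Cycloaddition of F1 with 3 under (5R)-5-benzyl-2,2,3-trimethylimidazolidin-4-one hydrochloride (20 mol%, MeCN/H2O, −10 °C → rt) should give the 4α-formyl 6α-boryl adduct F2; the benzyl group of the (E)-iminium ion shields the Si face, so the diene adds endo to the Re face. Olefination of F2 with 14/LiHMDS as in step 7 should give the boryl dienoate F3, and perborate oxidation of F3 with retention gives 15.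

Step 8. The SN2 inversion at the hindered allylic C6 may be overtaken by elimination or by acyl transfer with retention. The fallback replaces SN2 inversion plus Pd–H delivery by a double-inversion substitution followed by a sigmatropic reduction; it sets out from 15 and returns at 17. Acylation of 15 (ClCO2Me, pyridine, DMAP) gives the 6α-methyl carbonate F4. Pd-catalysed allylic substitution (Pd2(dba)3, PPh3, THF) with N-isopropylidene-N′-(2-nitrobenzenesulfonyl)hydrazine should attack the less substituted terminus C6 anti to palladium, giving with net retention the 6α-N-allyl sulfonyl hydrazone F5. Hydrolysis of F5 (AcOH, CF3CH2OH/H2O) liberates the monoalkyl diazene, which loses dinitrogen by a retro-ene shift that delivers hydrogen suprafacially to the α-face of C7a, giving 17.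

Step 9. The palladium hydride may transfer hydrogen to C6 instead of C7a (untransposed alkene), or the π-allyl complex may undergo β-hydride elimination to a diene. The fallback uses a regiospecific sigmatropic transposition; it sets out from 16 and returns at 18. Methanolysis of 16 (K2CO3, MeOH) removes the formyl and the C-silyl group to give the 6β-alcohol with a terminal alkyne F6. Mitsunobu reaction of F6 with N-isopropylidene-N′-(2-nitrobenzenesulfonyl)hydrazine (PPh3, DEAD, THF) inverts C6 to the 6α-N-allyl sulfonyl hydrazone F7. Hydrolysis of F7 (CF3CH2OH/H2O) gives the diazene, whose retro-ene loss of dinitrogen places hydrogen on the α-face of C7a and the alkene at C6=C7, giving 18.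

**Further compounds**
F1 | step 4 | (E)-5-(trimethylsilyl)pent-2-en-4-ynal | C[Si](C)(C)C#C/C=C/C=O
F2 | step 4 | 6α-Bpin-5β-[(trimethylsilyl)ethynyl]-2,3,3a,4,5,6-hexahydro-1H-indene-4α-carbaldehyde | O=C[C@@H]1[C@@H]2CCCC2=C[C@H](B3OC(C)(C)C(C)(C)O3)[C@H]1C#C[Si](C)(C)C
F3 | step 4 | methyl (2E,4E)-5-{6α-Bpin-5β-[(trimethylsilyl)ethynyl]-2,3,3a,4,5,6-hexahydro-1H-inden-4α-yl}penta-2,4-dienoate | COC(=O)/C=C/C=C/[C@@H]1[C@@H]2CCCC2=C[C@H](B3OC(C)(C)C(C)(C)O3)[C@H]1C#C[Si](C)(C)C
F4 | step 8 | 6α-methyl carbonate of 15 | COC(=O)/C=C/C=C/[C@@H]1[C@@H]2CCCC2=C[C@H](OC(=O)OC)[C@H]1C#C[Si](C)(C)C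
F5 | step 8 | 6α-[N-(2-nitrobenzenesulfonyl)-N′-isopropylidenehydrazinyl] derivative with silyl alkyne | COC(=O)/C=C/C=C/[C@@H]1[C@@H]2CCCC2=C[C@H](N(N=C(C)C)S(=O)(=O)c3ccccc3[N+](=O)[O-])[C@H]1C#C[Si](C)(C)C
F6 | step 9 | methyl (2E,4E)-5-(5β-ethynyl-6β-hydroxy-2,3,3a,4,5,6-hexahydro-1H-inden-4α-yl)penta-2,4-dienoate | COC(=O)/C=C/C=C/[C@@H]1[C@@H]2CCCC2=C[C@@H](O)[C@H]1C#C
F7 | step 9 | 6α-[N-(2-nitrobenzenesulfonyl)-N′-isopropylidenehydrazinyl] derivative with terminal alkyne | COC(=O)/C=C/C=C/[C@@H]1[C@@H]2CCCC2=C[C@H](N(N=C(C)C)S(=O)(=O)c3ccccc3[N+](=O)[O-])[C@H]1C#C
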